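Cuts, in retrosynthetic order: the fourteen O–benzyl bonds and C8–Br of the lower unit; C3–OH and C4–H of the middle unit (back to a flav-3-ene); C4–C4a of the middle unit; the alkyne–C6 bond to the lower unit; O1–C2 of the middle unit; C4(upper)–C6(middle).
Enabling feature: C4 of the middle unit carries both C4a of its own ring A and C6 of the lower unit, and O1 lies para to the upper-unit attachment on ring A. An O1–C2–C3≡C4 aryl propargyl ether with the lower unit on the alkyne terminus therefore holds every atom of ring C and lacks only the C4–C4a bond.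
Forward: the pyran rings of the upper and lower units come ready-made from (−)-epicatechin and (+)-catechin. Phloroglucinol is attached to C4 of epicatechin and becomes ring A of the middle unit. Etherification, alkyne–aryl coupling and closure of the middle ring C follow, then hydration of the alkene and deprotection.
Stereochemistry: C2 and C3 of the upper and lower units come from the chiral pool. Upper C4 comes from β-face attack anti to the 2-aryl and 3-oxy groups. Middle C2 comes from an asymmetric alkynylation and is inverted once in a Mitsunobu step. Middle C3 and C4 arise together from syn hydroboration anti to the C2 aryl group.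

Key step: step 16

Assumption: (R,R)-ProPhenol is taken to direct the alkynylzinc reagent to the Re face of the aldehyde in step 8; if the sense of induction is the opposite, the equally available (S,S)-ligand is used and nothing else changes.

Step 1
Reactants: 1 (−)-epicatechin
Product: 2 5,7,3',4'-tetra-O-benzyl-(−)-epicatechin (2R,3R; free 3-OH)
Conditions: BnBr (4.4 equiv), K2CO3, DMF, 0 °C → rt
Reagents that add atoms: benzyl bromide, BrCc1ccccc1
Why: Williamson etherification with carbonate base alkylates only the four phenols, since the C3 alcohol is not deprotonated, and touches no stereocentre.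

Step 2
Reactants: 2 5,7,3',4'-tetra-O-benzyl-(−)-epicatechin
Product: 3 4β-(2-ethoxyethoxy)-5,7,3',4'-tetra-O-benzylepicatechin (2,3-cis-3,4-trans; free 3-OH)
Conditions: DDQ (2 equiv), 2-ethoxyethanol, CH2Cl2, rt
Reagents that add atoms: 2-ethoxyethanol, CCOCCO
Why: DDQ benzylic oxidation abstracts hydride from C4 to give a cation stabilised by the 5,7-dialkoxy ring A, and the alcohol traps it from the β face, anti to the α-oriented 2-aryl and 3-hydroxy groups.

Step 3
Reactants: 3 4β-(2-ethoxyethoxy)-5,7,3',4'-tetra-O-benzylepicatechin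
Product: 4 3,5,7,3',4'-penta-O-benzyl-4β-(2-ethoxyethoxy)epicatechin
Conditions: NaH, BnBr, DMF, 0 °C → rt
Reagents that add atoms: benzyl bromide, BrCc1ccccc1
Why: Williamson etherification of the secondary alkoxide caps the last hydroxyl, so that the later Mitsunobu step meets a single alcohol, and the C4 ether is inert to base.

Step 4
Reactants: 4 3,5,7,3',4'-penta-O-benzyl-4β-(2-ethoxyethoxy)epicatechin; 5 phloroglucinol
Product: 6 3,5,7,3',4'-penta-O-benzylepicatechin-(4β→2)-phloroglucinol (three free phenols)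
Conditions: 5 (5 equiv), Yb(OTf)3 (20 mol %), THF/CH2Cl2, 0 °C → rt
Reagents that add atoms: none
Why: In this Lewis-acid-promoted Friedel–Crafts alkylation the C4–O bond ionises to the ring-A-stabilised cation, the threefold-symmetric nucleophile (in excess) can give only one constitution, and it attacks from the β face anti to the 2-aryl and 3-benzyloxy groups, which sets the 3,4-trans (4β) centre.

Step 5
Reactants: 6 3,5,7,3',4'-penta-O-benzylepicatechin-(4β→2)-phloroglucinol
Product: 7 5-O-triisopropylsilyl ether of 6 (silyl group on the hydroxyl para to the flavanyl substituent; two ortho phenols free)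
Conditions: TIPSCl (1.05 equiv), imidazole, CH2Cl2/DMF, −20 → 0 °C
Reagents that add atoms: chlorotriisopropylsilane, CC(C)[Si](Cl)(C(C)C)C(C)C
Why: Sterically controlled silylation places the bulky silyl group on the only phenol flanked by two hydrogens, because the two ortho phenols are shielded by the flavan-4-yl substituent.

Step 6
Reactants: 7 5-O-triisopropylsilyl ether of 6
Product: 8 1,3-di-O-benzyl-5-O-triisopropylsilyl derivative of 6
Conditions: BnBr (2.5 equiv), K2CO3, DMF, 40 °C
Reagents that add atoms: benzyl bromide, BrCc1ccccc1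
Why: Williamson etherification caps the two remaining phenols, and the aryl triisopropylsilyl ether withstands anhydrous carbonate.

Step 7
Reactants: 8 1,3-di-O-benzyl-5-O-triisopropylsilyl derivative of 6
Product: 9 3,5-bis(benzyloxy)-4-(3,5,7,3',4'-penta-O-benzylepicatechin-4β-yl)phenol
Conditions: TBAF, AcOH (1:1), THF, 0 °C
Reagents that add atoms: none
Why: Fluoride-induced desilylation, buffered with acetic acid, frees only the para phenol and leaves the benzyl ethers and all stereocentres untouched.

Step 8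
Reactants: 10 3,4-bis(benzyloxy)benzaldehyde; 11 (trimethylsilyl)acetylene
Product: 13 (S)-1-[3,4-bis(benzyloxy)phenyl]-3-(trimethylsilyl)prop-2-yn-1-ol, via alkynylzinc reagent 12 (not isolated)
Conditions: 11 (3 equiv), Me2Zn (3 equiv), (R,R)-ProPhenol (10 mol %), Ph3P=O (20 mol %), toluene, 0 °C; then 10, 0 °C
Reagents that add atoms: dimethylzinc, C[Zn]C (methylzinc group of 12 only)
Why: In this catalytic asymmetric alkynylation of an aryl aldehyde the dinuclear zinc–ProPhenol complex binds aldehyde and alkynylzinc together and delivers the alkynyl group to the Re face, which sets the carbinol centre as S.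

Step 9
Reactants: 13 (S)-1-[3,4-bis(benzyloxy)phenyl]-3-(trimethylsilyl)prop-2-yn-1-ol
Product: 14 (R)-1-[3,4-bis(benzyloxy)phenyl]prop-2-yn-1-ol (same geometry as 13)
Conditions: K2CO3 (20 mol %), MeOH/THF, 0 °C → rt
Reagents that add atoms: none
Why: Base-catalysed protodesilylation cleaves only the C(sp)–Si bond, and the descriptor changes from S to R solely because ethynyl ranks below aryl.

Step 10
Reactants: 9 3,5-bis(benzyloxy)-4-(3,5,7,3',4'-penta-O-benzylepicatechin-4β-yl)phenol; 14 (R)-1-[3,4-bis(benzyloxy)phenyl]prop-2-yn-1-ol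
Product: 15 (S)-1-[3,4-bis(benzyloxy)phenyl]prop-2-ynyl ether of phenol 9 (terminal alkyne; ether oxygen para to the flavanyl group)
Conditions: PPh3, DIAD, toluene, −20 → 0 °C
Reagents that add atoms: none
Why: In the Mitsunobu etherification the phenol displaces the oxyphosphonium group by SN2 with inversion, a non-polar solvent and low temperature suppress ionisation of the electron-rich benzylic centre, and (R)-14 thus gives the (S)-ether with the geometry of C2 of the middle unit.

Step 11
Reactants: 16 (+)-catechin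
Product: 17 5,7,3',4'-tetra-O-benzyl-(+)-catechin (2R,3S; free 3-OH)
Conditions: BnBr (4.4 equiv), K2CO3, DMF, 0 °C → rt
Reagents that add atoms: benzyl bromide, BrCc1ccccc1
Why: Williamson etherification with carbonate base alkylates the four phenols only and leaves C2 and C3 unchanged.

Step 12
Reactants: 17 5,7,3',4'-tetra-O-benzyl-(+)-catechin
Product: 18 3,5,7,3',4'-penta-O-benzylcatechin
Conditions: NaH, BnBr, DMF, 0 °C → rt
Reagents that add atoms: benzyl bromide, BrCc1ccccc1
Why: Williamson etherification of the C3 alkoxide completes the protection without affecting the stereocentres.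

Step 13
Reactants: 18 3,5,7,3',4'-penta-O-benzylcatechin
Product: 19 8-bromo-3,5,7,3',4'-penta-O-benzylcatechin
Conditions: NBS (1.0 equiv), CH2Cl2, −78 → −20 °C
Reagents that add atoms: N-bromosuccinimide, O=C1CCC(=O)N1Br
Why: Electrophilic aromatic bromination with one equivalent of NBS at low temperature goes to C8, the most nucleophilic and less hindered position of ring A, and thereby blocks it.

Step 14
Reactants: 19 8-bromo-3,5,7,3',4'-penta-O-benzylcatechin
Product: 20 8-bromo-6-iodo-3,5,7,3',4'-penta-O-benzylcatechin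
Conditions: NIS (1.1 equiv), TFA (10 mol %), MeCN/CH2Cl2, 0 °C → rt, dark
Reagents that add atoms: N-iodosuccinimide, O=C1CCC(=O)N1I
Why: Electrophilic aromatic iodination with acid-activated NIS can only take the one free position of ring A, C6, which is activated by three oxygen substituents and far more electron-rich than ring B.

Step 15
Reactants: 15 (S)-1-[3,4-bis(benzyloxy)phenyl]prop-2-ynyl ether of phenol 9; 20 8-bromo-6-iodo-3,5,7,3',4'-penta-O-benzylcatechin
Product: 21 ether 15 bearing C6 of 8-bromo-3,5,7,3',4'-penta-O-benzylcatechin on the alkyne terminus (propargylic centre now R by ranking, geometry unchanged)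
Conditions: PdCl2(PPh3)2 (5 mol %), CuI (5 mol %), Et3N/DMF, degassed, 50 °C
Reagents that add atoms: none
Why: In the Sonogashira coupling zerovalent palladium inserts into the C–I bond much faster than into the C–Br bond, so only C6 is alkynylated, and the mild amine base leaves the propargylic centre intact.

Step 16
Reactants: 21 aryl propargyl ether with the lower unit on the alkyne
Product: 22 protected trimer with a flav-3-ene middle unit: penta-O-benzylepicatechin-(4β→6)-[(2S)-5,7,3',4'-tetra-O-benzylflav-3-ene]-(4→6)-8-bromo-penta-O-benzylcatechin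
Conditions: (JohnPhos)Au(MeCN)SbF6 (5 mol %), 4 Å MS, CH2Cl2, 0 °C → rt
Reagents that add atoms: none
Why: The cationic monovalent gold centre binds the alkyne and slips towards C3, because positive charge at C4 is stabilised by the trioxygenated ring A of the lower unit and disfavoured at C3 by the adjacent C2–O1 dipole; the carbon ortho to O1 on the phloroglucinol-derived ring attacks C4 anti to gold, the arenium ion rearomatises, and protodeauration of the C3–Au bond releases 22 and the catalyst. The closest known reaction type is the gold- or platinum-catalysed intramolecular hydroarylation of aryl propargyl ethers to 2H-chromenes, which includes internal aryl alkynes that give 4-aryl-2H-chromenes. Ring C of the middle unit (O1, C2, C3, C4, C4a, C8a) closes in the 6-endo-dig mode, and the polarisation described above disfavours the 5-exo alternative of attack at C3. No stereocentre is created, and C2 keeps its configuration because none of its bonds is broken, which is why a non-coordinating solvent, low temperature and exclusion of acid are chosen to avoid ionisation of the C2–O1 bond. Regioselectivity on ring A needs no control, since the two positions ortho to O1 are exchanged by rotation about the C4(upper)–aryl bond and either one gives the 4→6 linked skeleton. The chemoselectivity required is carbon attack by ring A in preference to 5-endo attack of a flanking benzyloxy oxygen of the lower unit at C3, and the same polarisation favours it by making C3 the gold-bearing, non-electrophilic carbon.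

Step 17
Reactants: 22 protected trimer with a flav-3-ene middle unit
Product: 24 tetradeca-O-benzyl-8-bromo-epicatechin-(4β→6)-catechin-(4α→6)-catechin (free 3-OH on the middle unit; bromine at C8 of the lower unit), via C3 alkylborane 23 (not isolated)
Conditions: BH3·THF (5 equiv), THF, 0 °C → rt; then 3 M NaOH, 30% H2O2, 0 °C
Reagents that add atoms: hydrogen peroxide, OO; borane–THF, B (boron of 23 only)
Why: In the hydroboration–oxidation borane adds syn from the β face anti to the C2 aryl group, with boron on the less substituted C3 and hydrogen on the diaryl-substituted C4, and oxidation with retention gives the 3β-hydroxyl and the 4α-aryl group, that is the 2,3-trans-3,4-trans array.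

Step 18
Reactants: 24 tetradeca-O-benzyl-8-bromo trimer
Product: 25 epicatechin-(4β→6)-catechin-(4α→6)-catechin (target, CNP0163146.4)
Conditions: H2 (1 atm), Pd(OH)2/C, NaOAc (1.2 equiv), THF/MeOH/H2O, rt
Reagents that add atoms: none
Why: Catalytic hydrogenolysis cleaves all fourteen benzyl ethers and hydrodehalogenates C8–Br, while the acetate buffer takes up the hydrogen bromide so that the acid-labile interflavan bonds and all eight stereocentres persist.

Compound list
1 | (−)-epicatechin | Oc1cc(O)c2c(c1)O[C@H](c1ccc(O)c(O)c1)[C@H](O)C2 | starting material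
2 | 5,7,3',4'-tetra-O-benzyl-(−)-epicatechin | O(Cc5ccccc5)c1cc(OCc5ccccc5)c2c(c1)O[C@H](c4ccc(OCc5ccccc5)c(OCc5ccccc5)c4)[C@H](O)C2 | intermediate
3 | 4β-(2-ethoxyethoxy)-5,7,3',4'-tetra-O-benzylepicatechin | O(Cc5ccccc5)c1cc(OCc5ccccc5)c2c(c1)O[C@H](c4ccc(OCc5ccccc5)c(OCc5ccccc5)c4)[C@H](O)[C@H]2OCCOCC | intermediate
4 | 3,5,7,3',4'-penta-O-benzyl-4β-(2-ethoxyethoxy)epicatechin | O(Cc5ccccc5)c1cc(OCc5ccccc5)c2c(c1)O[C@H](c4ccc(OCc5ccccc5)c(OCc5ccccc5)c4)[C@H](OCc5ccccc5)[C@H]2OCCOCC | intermediate
5 | phloroglucinol | Oc1cc(O)cc(O)c1 | starting material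
6 | penta-O-benzylepicatechin-(4β→2)-phloroglucinol | O(Cc5ccccc5)c1cc(OCc5ccccc5)c2c(c1)O[C@H](c4ccc(OCc5ccccc5)c(OCc5ccccc5)c4)[C@H](OCc5ccccc5)[C@H]2c7c(O)cc(O)cc7O | intermediate
7 | 5-O-triisopropylsilyl ether of 6 | O(Cc5ccccc5)c1cc(OCc5ccccc5)c2c(c1)O[C@H](c4ccc(OCc5ccccc5)c(OCc5ccccc5)c4)[C@H](OCc5ccccc5)[C@H]2c7c(O)cc(O[Si](C(C)C)(C(C)C)C(C)C)cc7O | intermediate
8 | 1,3-di-O-benzyl-5-O-triisopropylsilyl derivative of 6 | O(Cc5ccccc5)c1cc(OCc5ccccc5)c2c(c1)O[C@H](c4ccc(OCc5ccccc5)c(OCc5ccccc5)c4)[C@H](OCc5ccccc5)[C@H]2c7c(OCc5ccccc5)cc(O[Si](C(C)C)(C(C)C)C(C)C)cc7OCc5ccccc5 | intermediate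
9 | 3,5-bis(benzyloxy)-4-(penta-O-benzylepicatechin-4β-yl)phenol | O(Cc5ccccc5)c1cc(OCc5ccccc5)c2c(c1)O[C@H](c4ccc(OCc5ccccc5)c(OCc5ccccc5)c4)[C@H](OCc5ccccc5)[C@H]2c7c(OCc5ccccc5)cc(O)cc7OCc5ccccc5 | intermediate
10 | 3,4-bis(benzyloxy)benzaldehyde | O=Cc1ccc(OCc2ccccc2)c(OCc2ccccc2)c1 | starting material
11 | (trimethylsilyl)acetylene | C#C[Si](C)(C)C | starting material
12 | methyl[(trimethylsilyl)ethynyl]zinc | C[Zn]C#C[Si](C)(C)C | intermediate
13 | (S)-1-[3,4-bis(benzyloxy)phenyl]-3-(trimethylsilyl)prop-2-yn-1-ol | O[C@@H](c1ccc(OCc2ccccc2)c(OCc2ccccc2)c1)C#C[Si](C)(C)C | intermediate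
14 | (R)-1-[3,4-bis(benzyloxy)phenyl]prop-2-yn-1-ol | O[C@@H](c1ccc(OCc2ccccc2)c(OCc2ccccc2)c1)C#C | intermediate
15 | (S)-1-[3,4-bis(benzyloxy)phenyl]prop-2-ynyl ether of 9 | O(Cc5ccccc5)c1cc(OCc5ccccc5)c2c(c1)O[C@H](c4ccc(OCc5ccccc5)c(OCc5ccccc5)c4)[C@H](OCc5ccccc5)[C@H]2c7c(OCc5ccccc5)cc(O[C@H](c4ccc(OCc5ccccc5)c(OCc5ccccc5)c4)C#C)cc7OCc5ccccc5 | intermediate
16 | (+)-catechin | Oc1cc(O)c2c(c1)O[C@H](c1ccc(O)c(O)c1)[C@@H](O)C2 | starting material
17 | 5,7,3',4'-tetra-O-benzyl-(+)-catechin | O(Cc5ccccc5)c1cc(OCc5ccccc5)c2c(c1)O[C@H](c4ccc(OCc5ccccc5)c(OCc5ccccc5)c4)[C@@H](O)C2 | intermediate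
18 | 3,5,7,3',4'-penta-O-benzylcatechin | O(Cc5ccccc5)c1cc(OCc5ccccc5)c2c(c1)O[C@H](c4ccc(OCc5ccccc5)c(OCc5ccccc5)c4)[C@@H](OCc5ccccc5)C2 | intermediate
19 | 8-bromo-3,5,7,3',4'-penta-O-benzylcatechin | O(Cc5ccccc5)c1cc(OCc5ccccc5)c2c(c1Br)O[C@H](c4ccc(OCc5ccccc5)c(OCc5ccccc5)c4)[C@@H](OCc5ccccc5)C2 | intermediate
20 | 8-bromo-6-iodo-3,5,7,3',4'-penta-O-benzylcatechin | O(Cc5ccccc5)c1c(I)c(OCc5ccccc5)c2c(c1Br)O[C@H](c4ccc(OCc5ccccc5)c(OCc5ccccc5)c4)[C@@H](OCc5ccccc5)C2 | intermediate
21 | aryl propargyl ether with the lower unit on the alkyne (precursor of the key step) | O(Cc5ccccc5)c1cc(OCc5ccccc5)c2c(c1)O[C@H](c4ccc(OCc5ccccc5)c(OCc5ccccc5)c4)[C@H](OCc5ccccc5)[C@H]2c7c(OCc5ccccc5)cc(O[C@H](c4ccc(OCc5ccccc5)c(OCc5ccccc5)c4)C#Cc1c(OCc5ccccc5)c(Br)c3c(c1OCc5ccccc5)C[C@H](OCc5ccccc5)[C@@H](c4ccc(OCc5ccccc5)c(OCc5ccccc5)c4)O3)cc7OCc5ccccc5 | intermediate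
22 | protected trimer with a flav-3-ene middle unit (product of the key step) | O(Cc5ccccc5)c1cc(OCc5ccccc5)c2c(c1)O[C@H](c4ccc(OCc5ccccc5)c(OCc5ccccc5)c4)[C@H](OCc5ccccc5)[C@H]2c1c(OCc5ccccc5)cc2c(c1OCc5ccccc5)C(c1c(OCc5ccccc5)c(Br)c3c(c1OCc5ccccc5)C[C@H](OCc5ccccc5)[C@@H](c4ccc(OCc5ccccc5)c(OCc5ccccc5)c4)O3)=C[C@@H](c4ccc(OCc5ccccc5)c(OCc5ccccc5)c4)O2 | intermediate
23 | C3 alkylborane of the middle unit (3β-boryl, 4α-aryl) | O(Cc5ccccc5)c1cc(OCc5ccccc5)c2c(c1)O[C@H](c4ccc(OCc5ccccc5)c(OCc5ccccc5)c4)[C@H](OCc5ccccc5)[C@H]2c1c(OCc5ccccc5)cc2c(c1OCc5ccccc5)[C@@H](c1c(OCc5ccccc5)c(Br)c3c(c1OCc5ccccc5)C[C@H](OCc5ccccc5)[C@@H](c4ccc(OCc5ccccc5)c(OCc5ccccc5)c4)O3)[C@H](B)[C@@H](c4ccc(OCc5ccccc5)c(OCc5ccccc5)c4)O2 | intermediate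
24 | tetradeca-O-benzyl-8-bromo-epicatechin-(4β→6)-catechin-(4α→6)-catechin | O(Cc5ccccc5)c1cc(OCc5ccccc5)c2c(c1)O[C@H](c4ccc(OCc5ccccc5)c(OCc5ccccc5)c4)[C@H](OCc5ccccc5)[C@H]2c1c(OCc5ccccc5)cc2c(c1OCc5ccccc5)[C@@H](c1c(OCc5ccccc5)c(Br)c3c(c1OCc5ccccc5)C[C@H](OCc5ccccc5)[C@@H](c4ccc(OCc5ccccc5)c(OCc5ccccc5)c4)O3)[C@H](O)[C@@H](c4ccc(OCc5ccccc5)c(OCc5ccccc5)c4)O2 | intermediate
25 | epicatechin-(4β→6)-catechin-(4α→6)-catechin | Oc1cc(O)c2c(c1)O[C@H](c1ccc(O)c(O)c1)[C@H](O)[C@H]2c1c(O)cc2c(c1O)[C@@H](c1c(O)cc3c(c1O)C[C@H](O)[C@@H](c1ccc(O)c(O)c1)O3)[C@H](O)[C@@H](c1ccc(O)c(O)c1)O2 | target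

Total step count: 18. Longest linear sequence: 12 steps from (−)-epicatechin (steps 1–7, 10, 15, 16, 17, 18).

Steps most likely to fail

Step 16. Crowding at the alkyne terminus, which is flanked by two benzyloxy groups, may slow carbon attack. The metal could then ionise the C2–O1 bond, with loss of configuration or cleavage of the ether. Alternatively, a flanking benzyloxy oxygen could attack the alkyne with benzyl transfer.
The fallback sets out from 15 and 19 and comes back at 24.
- The ring is closed on the unhindered terminal alkyne: 15 with the same gold catalyst should give the nona-O-benzyl epicatechin-(4β→6)-flav-3-ene dimer F1.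
- OsO4/NMO dihydroxylation anti to the C2 aryl group should give the 2,3-trans-3,4-cis flavan-3,4-diol F2.
- Yb(OTf)3 or BF3·OEt2 then ionises the benzylic C4 hydroxyl in the presence of excess 19. Its C8 is blocked by bromine, so it can only react at C6, and the C4–C6 bond should form trans to the 3-hydroxyl to give 24 directly.

Step 17. Addition to the hindered trisubstituted alkene may be slow, and the chiral neighbouring units may erode facial selectivity. The C3 borane may also undergo β-elimination with opening of the C2–O1 bond.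

Step 10. The oxyphosphonium intermediate sits on a benzylic and propargylic carbon bearing an electron-rich aryl group. It may ionise in part, which would erode the configuration of the future C2. Any epimer formed is a diastereomer and can be removed by chromatography.
The fallback sets out from 10 and 9 and comes back at 15.
- Ethynylmagnesium bromide adds to 10 to give the racemic 1-[3,4-bis(benzyloxy)phenyl]prop-2-yn-1-ol F3.
- Methyl chloroformate and pyridine convert it into the racemic propargylic methyl carbonate F4.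
- A copper-catalysed enantioselective propargylic etherification follows (CuOTf·0.5C6H6, chiral pybox ligand, iPr2NEt, 0 °C). It joins F4 to phenol 9 through a planar allenylidene complex of monovalent copper.
- The ligand, not an inversion, fixes the configuration, and cation stabilisation by ring B is no longer a liability. The pybox enantiomer is chosen to give the (S)-ether 15.

Further compounds
F1 | step 16 | nona-O-benzyl epicatechin-(4β→6)-flav-3-ene dimer (C4 of the flavene unsubstituted, 2-aryl α) | O(Cc5ccccc5)c1cc(OCc5ccccc5)c2c(c1)O[C@H](c4ccc(OCc5ccccc5)c(OCc5ccccc5)c4)[C@H](OCc5ccccc5)[C@H]2c1c(OCc5ccccc5)cc2c(c1OCc5ccccc5)C=C[C@@H](c4ccc(OCc5ccccc5)c(OCc5ccccc5)c4)O2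
F2 | step 16 | nona-O-benzyl epicatechin-(4β→6)-(2,3-trans-3,4-cis-flavan-3β,4β-diol) | O(Cc5ccccc5)c1cc(OCc5ccccc5)c2c(c1)O[C@H](c4ccc(OCc5ccccc5)c(OCc5ccccc5)c4)[C@H](OCc5ccccc5)[C@H]2c1c(OCc5ccccc5)cc2c(c1OCc5ccccc5)[C@H](O)[C@H](O)[C@@H](c4ccc(OCc5ccccc5)c(OCc5ccccc5)c4)O2
F3 | step 10 | racemic 1-[3,4-bis(benzyloxy)phenyl]prop-2-yn-1-ol | OC(c1ccc(OCc2ccccc2)c(OCc2ccccc2)c1)C#C
F4 | step 10 | racemic 1-[3,4-bis(benzyloxy)phenyl]prop-2-ynyl methyl carbonate | COC(=O)OC(c1ccc(OCc2ccccc2)c(OCc2ccccc2)c1)C#C
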